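A charge of 0.10 M of solid substrate stands above the solubility of 47 mM, and the pitfall is to expect a saturated flask with solid left in it.

    starting material ⇌ target + by-product (K1 = 0.079 M, k1 = 0.018 s⁻¹)
    solid substrate ⇌ starting material, rate k2*(cs2 - [starting material]) while solid is left; crystals form when [starting material] > cs2 (cs2 = 47 mM, k2 = 0.091 s⁻¹)
    starting material ⇌ dormant form (K3 = 0.59, k3 = 0.0029 s⁻¹)

solid substrate 0.10 M; time 80 min

- solid substrate is a solid; its amount is given per volume of the solution
- at the start none of the solid substrate is in solution
- what has only dissolved of solid substrate counts as not reacted
- the reaction counts as stopped when no species that holds the solid substrate changes by six tenths of a point or more over the second half of the time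
- starting material means what is dissolved; the solid is not counted in it
- run time (flask): 80 min

* why nothing more happens at 80 min, or that something still does (for what has run out or reacted, a solid counts together with what of it has only dissolved) (forward and back rates have come level / all of the solid substrate has reacted / it is still moving)
* the target standing at 80 min, as a percentage of the solid substrate charged
* the starting material standing at 80 min, as a percentage of the solid substrate charged

Our reckoning starts from the times: the forward half-lives, 0.642 min for target formation and 3.98 min for the dormant form, are short against 80 min, so we take this flask to equilibrium. Starting material and dormant form then stand in a fixed ratio and act as one pool, which gives target and by-product with an apparent equilibrium constant, the first constant divided by one plus the second: 0.0497 M.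

If the solid dissolves, target squared over charge minus target equals this constant. While the solid does dissolve, this equation sends target towards the charge when the charge is small against the constant, and towards the square root of their product when it is large. The quadratic joins both ends at 0.0499 M. That leaves starting material at 0.0315 M, less than the solubility, so we expect no solid to stay.

The forecast agrees: forward and back rates have come level, target 49.9% (49% to 51%), starting material 31.5% (30.5% to 32.5%), since “both equilibria relax in minutes at most”.

In the simulation forward and back rates have come level, with target 49.9% and starting material 31.5%.

With the dormant form struck out of this flask, 0.0497 M becomes 0.079 M, and the same quadratic puts starting material at 0.0422 M, nearer the solubility but still below it; the simulated run gives 42.2% of the charge.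

For the neighbour flask with 0.060 M of solid substrate, 0.0497 M gives target 0.0351 M, or 58.5% of its charge, and starting material 26.0%. The simulation of that flask gives 58.6% and 26.1%.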